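(The numbers are made up; what happens was integrated by code.)

We read this flask at 5.0 d, and that time is the first thing to weigh.

    L ⇌ D, rate k1*(csat - [D]) (k1 = 0.14 min⁻¹, csat = 4.1 mM)
    J + D → J.D (k2 = 6.4 M⁻¹ min⁻¹)
    2 J → J2 (k3 = 0.54 M⁻¹ min⁻¹)

J 0.050 M; L 4.1 mM (held); time 5.0 d

* why nothing more happens at 5.0 d, or that something still does (all of J has reacted / forward and back rates have come level / it is still moving)
* part of the J gone at 5.0 d
* the J.D standing at 5.0 d, as a percentage of the J charged

- percent here means J units held: one J2 counts as two
- a doubled species enters its step squared and goes two at a time
- at the start none of D is dissolved
- the reaction counts as stopped when no species that holds the J changes by six tenths of a point or more over the second half of the time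
- run time (flask): 5.0 d

With D at saturation a J lives about 38.1 min, far shorter than the reading time, so we expect the reading to find a finished split between J.D and J2, and that split is what we reckon. But the charge stands above the transfer amount 0.0219 M, the J at which D is taken up as fast as its transfer coefficient renews it, so D sags below saturation while J is plentiful, and we hold it at its steady level (quasi-steady state). The two steps then consume J equally at one amount, the crossover amount 0.0146 M, and since the charge is 3.43 times that, J2 takes the larger share at first. The share going to J.D (instantaneous selectivity) is 12.9% at the charge, 31.2% at 0.0250 M, and tends to one as J vanishes, so Simpson's rule gives 39.6% of the charge as J.D. That figure takes D at its steady level from the first moment, but D begins at nothing and, with J at the charge taking it up, needs about 2.17 min to come up to that level, which is shorter than the 18.5 min first half-life of J by dimerisation alone, so we commit to a little under it.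

The forecast said all of J has reacted, with 100% of J gone and 37% as J.D, the filling of D being what “takes gas away from product”.

The simulation gives all of J has reacted, with 100% gone and 37.1% as J.D, which is 2.5 percentage points under our Simpson figure.

The neighbouring flask, charged with 0.013 M of J and otherwise the same, starts at 0.890 times the crossover amount, so in that flask the reckoned share of J.D leads from the charge on. That share is 54.0% at the charge and 74.2% at 0.00650 M, and the same rule gives 75.2%. The simulated neighbour flask ends with 0% of its J left and 71.7% as J.D, 3.5 points under that reckoning.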